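The route rests on disconnecting C5–C10 (ring B) and C3–C4 (ring A) of the trans-decalin. The exocyclic C9=C11 styrene, flanked by the C8 methyl stereocentre and quaternary C10, is read as the remnant of an aryl-stabilised C10–C9–C11 allyl cation. Ionising an acyclic C10 tertiary allylic alcohol lets the prenyl alkene close ring B at C10 and the resulting C4 cation be captured ipso by a Z-vinylsilane to close ring A. Both rings, two C–C bonds and the C5 and C10 centres thus arise in one operation under control of C8, which comes from (S)-citronellic acid. The precursor is that carbinol, bearing the trimethoxyaryl alkene on C9, the prenyl chain on C8 and the Z-vinylsilane arm on C10.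

Key step: step 7

Remark 1: drimane numbering is used throughout, also for acyclic intermediates (C1–C3 arm, C4 gem-dimethyl carbon, C5–C10, C11 benzylic carbon, C1′–C6′ aryl carbons).
Remark 2: aryl sulfates are written in the neutral hydrogen sulfate form of the target; 22 and 23 would be handled as pyridinium or potassium salts and brought to the acid form by cation exchange.
Remark 3: alcohols 11 and 12 are mixtures of C10 epimers, which is of no consequence because C10 becomes planar in step 7; both are acid-sensitive and would be purified on triethylamine-deactivated silica.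

Step 1
Reactants: 1 (S)-citronellic acid
Product: 3 (3S)-N-methoxy-N,3,7-trimethyloct-6-enamide, via acyl imidazolide 2 (not isolated)
Conditions: CDI, CH2Cl2, rt; then MeNH(OMe)·HCl, rt
Reagents that add atoms: N,O-dimethylhydroxylamine hydrochloride, CNOC.Cl
Why: CDI-mediated amidation through the acyl imidazolide gives the N-methoxy-N-methylamide (Weinreb amide) without touching the C8 stereocentre, which is β to the carbonyl group.

Step 2
Reactants: 3 (3S)-N-methoxy-N,3,7-trimethyloct-6-enamide; 4 2,4,5-trimethoxybenzaldehyde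
Product: 6 (3S)-2-[hydroxy(2,4,5-trimethoxyphenyl)methyl]-N-methoxy-N,3,7-trimethyloct-6-enamide, via lithium enolate 5 (not isolated)
Conditions: LDA, THF, −78 °C; then 4, −78 °C; AcOH, −78 °C
Reagents that add atoms: none
Why: Directed aldol addition of the preformed lithium amide enolate to a non-enolisable aldehyde forms C9–C11 without crossed products, and the two new stereocentres (C9, C11) need no control because both are lost in step 3.

Step 3
Reactants: 6 (3S)-2-[hydroxy(2,4,5-trimethoxyphenyl)methyl]-N-methoxy-N,3,7-trimethyloct-6-enamide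
Product: 8 (2E,3S)-N-methoxy-N,3,7-trimethyl-2-[(2,4,5-trimethoxyphenyl)methylidene]oct-6-enamide, via mesylate 7 (not isolated)
Conditions: MsCl, Et3N, CH2Cl2, 0 °C; then DBU, rt
Reagents that add atoms: none
Why: Mesylation followed by base-induced β-elimination (aldol dehydration, E1cB type) gives the conjugated amide, for which the E isomer with the aryl group trans to the carbonyl group and cis to C8 is expected as the more stable one; base is present throughout so that the electron-rich benzylic mesylate eliminates and does not ionise toward the prenyl alkene.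

Step 4
Reactants: 8 (2E,3S)-N-methoxy-N,3,7-trimethyl-2-[(2,4,5-trimethoxyphenyl)methylidene]oct-6-enamide
Product: 9 (3E,4S)-4,8-dimethyl-3-[(2,4,5-trimethoxyphenyl)methylidene]non-7-en-2-one
Conditions: MeMgBr, THF, 0 °C; aq. NH4Cl
Reagents that add atoms: methylmagnesium bromide, C[Mg]Br
Why: Weinreb ketone synthesis: the chelated tetrahedral magnesium intermediate holds until work-up, so a single methyl group is added and C10 is delivered as the methyl ketone.

Step 5
Reactants: 9 (3E,4S)-4,8-dimethyl-3-[(2,4,5-trimethoxyphenyl)methylidene]non-7-en-2-one; 10 3-bromo-1-(trimethylsilyl)prop-1-yne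
Product: 11 (5E,6S)-4,6,10-trimethyl-5-[(2,4,5-trimethoxyphenyl)methylidene]-1-(trimethylsilyl)undec-9-en-1-yn-4-ol
Conditions: Zn dust, THF, 0 °C → rt; aq. NH4Cl
Reagents that add atoms: none
Why: Barbier-type propargylation: the allenylzinc bromide formed from 10 adds through its CH2 terminus (SE2′) to the ketone carbonyl in a 1,2 sense and gives the silylated homopropargylic tertiary alcohol, whose C10 configuration is irrelevant because C10 is ionised in step 7.

Step 6
Reactants: 11 (5E,6S)-4,6,10-trimethyl-5-[(2,4,5-trimethoxyphenyl)methylidene]-1-(trimethylsilyl)undec-9-en-1-yn-4-ol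
Product: 12 (1Z,5E,6S)-4,6,10-trimethyl-5-[(2,4,5-trimethoxyphenyl)methylidene]-1-(trimethylsilyl)undeca-1,9-dien-4-ol
Conditions: H2 (1 atm, 1 equiv uptake), Lindlar catalyst, quinoline, hexane–EtOAc, rt
Reagents that add atoms: none
Why: Lindlar semi-hydrogenation adds H2 syn to the silylalkyne and gives the Z-vinylsilane, while the two trisubstituted alkenes are not reduced on the poisoned catalyst.

Step 7
Reactants: 12 (1Z,5E,6S)-4,6,10-trimethyl-5-[(2,4,5-trimethoxyphenyl)methylidene]-1-(trimethylsilyl)undeca-1,9-dien-4-ol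
Product: 15 (5S,8S,10S,9(11)E)-11-(2,4,5-trimethoxyphenyl)drima-2,9(11)-diene, via allyl cation 13 (not isolated), via ring-B C4 cation 14 (not isolated)
Conditions: SnCl4 (2 equiv), CH2Cl2, −78 → −40 °C; aq. NaHCO3
Reagents that add atoms: none
Why: Proposed new method: SnCl4 ionises the C10 tertiary allylic alcohol to the planar aryl-stabilised C10–C9–C11 allyl cation 13, C5 of the prenyl alkene bonds to C10 to give the exocyclic tertiary C4 cation 14, and C3 of the Z-vinylsilane attacks C4 ipso, after which the β-silyl cation at C2 loses silicon and leaves C2=C3; the closest known reaction type is the cation–olefin polycyclisation initiated by an allylic alcohol and terminated by a vinylsilane, which is applied here with the terminating arm on the initiating carbon, so that ring B forms before ring A through an exocyclic cation, a topology not yet demonstrated. Ring B closes 6-exo with respect to the C5=C4 alkene through a chair, and ring A closes 6-endo with respect to the vinylsilane, whose Z geometry lets the C–Si bond align with the developing C2 cation inside the new ring. C5 is controlled by C8: A(1,3) strain with the aryl group, which sits cis to C8 on C9=C11, holds C8–H in the allyl plane and the C8 methyl axial, so C5 bonds to the face of C10 opposite that methyl with the CMe2 unit equatorial and C5–H axial. C10 is controlled by the same chair: the arm, the bulkier C10 substituent, takes the in-plane site next to C11–H and becomes equatorial, the methyl takes the site next to C8 and becomes axial and syn to the C8 methyl, and capture of the C4 cation by the equatorial arm then gives the trans ring fusion. The step needs bonding at C10 and not at benzylic C11, which is secured because reaction at C10 keeps C9=C11 conjugated with the arene and avoids a tetrasubstituted C9=C10 alkene wedged between C8 and an aryl-bearing C11; the prenyl alkene, the stronger π-nucleophile, reacts first and the vinylsilane only meets the far more electrophilic C4 cation.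

Step 8
Reactants: 15 (5S,8S,10S,9(11)E)-11-(2,4,5-trimethoxyphenyl)drima-2,9(11)-diene
Product: 16 (5S,8S,10S,9(11)E)-11-(2,4,5-trimethoxyphenyl)drim-9(11)-ene
Conditions: TsNHNH2, NaOAc, DME–H2O, reflux
Reagents that add atoms: none
Why: Diimide reduction transfers H2 in a concerted syn fashion to the cis-disubstituted C2=C3 alkene and leaves the trisubstituted, doubly flanked C9=C11 styrene untouched, with no metal present that could move or isomerise either alkene.

Step 9
Reactants: 16 (5S,8S,10S,9(11)E)-11-(2,4,5-trimethoxyphenyl)drim-9(11)-ene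
Product: 18 (5S,8S,10S,9(11)E)-11-(3-formyl-2,4,5-trimethoxyphenyl)drim-9(11)-ene, via aryllithium 17 (not isolated)
Conditions: n-BuLi, TMEDA, THF, 0 °C; then DMF, −78 °C → rt; H2O
Reagents that add atoms: N,N-dimethylformamide, CN(C)C=O
Why: Directed ortho-metalation removes C3′–H, the only ring hydrogen flanked by two methoxy groups, and formylation of the aryllithium with DMF places the aldehyde between O2′ and O4′.

Step 10
Reactants: 18 (5S,8S,10S,9(11)E)-11-(3-formyl-2,4,5-trimethoxyphenyl)drim-9(11)-ene
Product: 19 (5S,8S,10S,9(11)E)-11-(3-formyl-4-methoxy-2,5-dioxocyclohexa-3,6-dien-1-yl)drim-9(11)-ene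
Conditions: CAN, MeCN–H2O, 0 °C
Reagents that add atoms: water, O
Why: Ceric ammonium nitrate oxidative demethylation converts the para-related 2′- and 5′-methoxy groups into the p-quinone by ipso attack of water on the arene radical cation, and the 4′-methoxy group survives as a vinylogous ester.

Step 11
Reactants: 19 (5S,8S,10S,9(11)E)-11-(3-formyl-4-methoxy-2,5-dioxocyclohexa-3,6-dien-1-yl)drim-9(11)-ene
Product: 20 (5S,8S,10S,9(11)E)-11-[4-(allyloxy)-3-formyl-2,5-dioxocyclohexa-3,6-dien-1-yl]drim-9(11)-ene
Conditions: allyl alcohol (solvent), PPTS (cat.), rt, dark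
Reagents that add atoms: allyl alcohol, C=CCO
Why: Vinylogous transesterification by addition–elimination, the alkoxy exchange known for 2-alkoxy-1,4-quinones, is favoured here because C4′ is the β-carbon of both the C2′ enone and the formyl enal, so methanol is replaced by the allyl group that can later be removed under neutral conditions.

Step 12
Reactants: 20 (5S,8S,10S,9(11)E)-11-[4-(allyloxy)-3-formyl-2,5-dioxocyclohexa-3,6-dien-1-yl]drim-9(11)-ene
Product: 21 (5S,8S,10S,9(11)E)-11-[4-(allyloxy)-3-formyl-2,5-dihydroxyphenyl]drim-9(11)-ene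
Conditions: Na2S2O4, THF–H2O, rt, argon
Reagents that add atoms: none
Why: Dithionite reduction of the quinone to the hydroquinone frees exactly O2′ and O5′, the two oxygens to be sulfated, while O4′ stays allylated and the aldehyde and alkenes are not reduced.

Step 13
Reactants: 21 (5S,8S,10S,9(11)E)-11-[4-(allyloxy)-3-formyl-2,5-dihydroxyphenyl]drim-9(11)-ene
Product: 22 (5S,8S,10S,9(11)E)-11-[4-(allyloxy)-3-formyl-2,5-bis(sulfooxy)phenyl]drim-9(11)-ene
Conditions: SO3·pyridine (excess), pyridine, 50 °C, argon
Reagents that add atoms: sulfur trioxide–pyridine complex, [O-]S(=O)(=O)[n+]1ccccc1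
Why: O-Sulfation of phenols with the sulfur trioxide–pyridine complex converts both free hydroxyls into sulfate monoesters, with excess reagent and gentle warming to reach the flanked, hydrogen-bonded 2′-OH.

Step 14
Reactants: 22 (5S,8S,10S,9(11)E)-11-[4-(allyloxy)-3-formyl-2,5-bis(sulfooxy)phenyl]drim-9(11)-ene
Product: 23 (5S,8S,10S,9(11)E)-11-[3-formyl-4-hydroxy-2,5-bis(sulfooxy)phenyl]drim-9(11)-ene (CNP0309628.1)
Conditions: Pd(PPh3)4 (cat.), K2CO3, MeOH, rt; then Dowex 50 (H+), 0 °C
Reagents that add atoms: none
Why: Palladium(0)-catalysed deallylation (Tsuji–Trost type π-allyl formation with transfer of the allyl group to methanol) frees O4′ under conditions that leave the aryl sulfates, the aldehyde and the C9=C11 alkene untouched.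

Compound list
1 | (S)-citronellic acid, (3S)-3,7-dimethyloct-6-enoic acid | C[C@H](CC(=O)O)CCC=C(C)C | starting material
2 | (3S)-1-(imidazol-1-yl)-3,7-dimethyloct-6-en-1-one (acyl imidazolide of 1) | C[C@H](CC(=O)n1ccnc1)CCC=C(C)C | intermediate (not isolated)
3 | (3S)-N-methoxy-N,3,7-trimethyloct-6-enamide | C[C@H](CC(=O)N(C)OC)CCC=C(C)C | intermediate
4 | 2,4,5-trimethoxybenzaldehyde | COc1cc(OC)c(OC)cc1C=O | starting material
5 | lithium (Z)-enolate of 3 | C[C@H](/C=C(\O[Li])N(C)OC)CCC=C(C)C | intermediate (not isolated)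
6 | (3S)-2-[hydroxy(2,4,5-trimethoxyphenyl)methyl]-N-methoxy-N,3,7-trimethyloct-6-enamide, diastereomer mixture at C9 and C11 | C[C@H](C(C(O)c1cc(OC)c(OC)cc1OC)C(=O)N(C)OC)CCC=C(C)C | intermediate
7 | methanesulfonate of 6 at the benzylic (C11) oxygen | C[C@H](C(C(OS(C)(=O)=O)c1cc(OC)c(OC)cc1OC)C(=O)N(C)OC)CCC=C(C)C | intermediate (not isolated)
8 | (2E,3S)-N-methoxy-N,3,7-trimethyl-2-[(2,4,5-trimethoxyphenyl)methylidene]oct-6-enamide | C[C@H](/C(=C\c1cc(OC)c(OC)cc1OC)C(=O)N(C)OC)CCC=C(C)C | intermediate
9 | (3E,4S)-4,8-dimethyl-3-[(2,4,5-trimethoxyphenyl)methylidene]non-7-en-2-one | C[C@H](/C(=C\c1cc(OC)c(OC)cc1OC)C(C)=O)CCC=C(C)C | intermediate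
10 | 3-bromo-1-(trimethylsilyl)prop-1-yne | C[Si](C)(C)C#CCBr | starting material
11 | (5E,6S)-4,6,10-trimethyl-5-[(2,4,5-trimethoxyphenyl)methylidene]-1-(trimethylsilyl)undec-9-en-1-yn-4-ol, both C10 epimers | C[C@H](/C(=C\c1cc(OC)c(OC)cc1OC)C(C)(O)CC#C[Si](C)(C)C)CCC=C(C)C | intermediate
12 | (1Z,5E,6S)-4,6,10-trimethyl-5-[(2,4,5-trimethoxyphenyl)methylidene]-1-(trimethylsilyl)undeca-1,9-dien-4-ol, both C10 epimers (cyclisation precursor) | C[C@H](/C(=C\c1cc(OC)c(OC)cc1OC)C(C)(O)C/C=C\[Si](C)(C)C)CCC=C(C)C | intermediate
13 | C10–C9–C11 allyl cation from 12, drawn as the C10 cation, aryl cis to C8 | C[C@H](/C(=C\c1cc(OC)c(OC)cc1OC)[C+](C)C/C=C\[Si](C)(C)C)CCC=C(C)C | intermediate (not isolated)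
14 | ring-B monocycle with the 2-propyl cation (C4) on C5 and the Z-vinylsilane arm equatorial on C10, configuration at C5, C8, C10 as in 15 | C[C@H]1CC[C@@H]([C+](C)C)[C@](C)(C/C=C\[Si](C)(C)C)/C1=C/c1cc(OC)c(OC)cc1OC | intermediate (not isolated)
15 | (5S,8S,10S,9(11)E)-11-(2,4,5-trimethoxyphenyl)drima-2,9(11)-diene | C[C@H]1CC[C@H]2C(C)(C)C=CC[C@]2(C)/C1=C/c1cc(OC)c(OC)cc1OC | intermediate
16 | (5S,8S,10S,9(11)E)-11-(2,4,5-trimethoxyphenyl)drim-9(11)-ene | C[C@H]1CC[C@H]2C(C)(C)CCC[C@]2(C)/C1=C/c1cc(OC)c(OC)cc1OC | intermediate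
17 | 3′-lithio derivative of 16 | C[C@H]1CC[C@H]2C(C)(C)CCC[C@]2(C)/C1=C/c1cc(OC)c(OC)c([Li])c1OC | intermediate (not isolated)
18 | (5S,8S,10S,9(11)E)-11-(3-formyl-2,4,5-trimethoxyphenyl)drim-9(11)-ene | C[C@H]1CC[C@H]2C(C)(C)CCC[C@]2(C)/C1=C/c1cc(OC)c(OC)c(C=O)c1OC | intermediate
19 | (5S,8S,10S,9(11)E)-11-(3-formyl-4-methoxy-2,5-dioxocyclohexa-3,6-dien-1-yl)drim-9(11)-ene (2′,5′-quinone) | C[C@H]1CC[C@H]2C(C)(C)CCC[C@]2(C)/C1=C/C3=CC(=O)C(OC)=C(C=O)C3=O | intermediate
20 | (5S,8S,10S,9(11)E)-11-[4-(allyloxy)-3-formyl-2,5-dioxocyclohexa-3,6-dien-1-yl]drim-9(11)-ene | C[C@H]1CC[C@H]2C(C)(C)CCC[C@]2(C)/C1=C/C3=CC(=O)C(OCC=C)=C(C=O)C3=O | intermediate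
21 | (5S,8S,10S,9(11)E)-11-[4-(allyloxy)-3-formyl-2,5-dihydroxyphenyl]drim-9(11)-ene | C[C@H]1CC[C@H]2C(C)(C)CCC[C@]2(C)/C1=C/c1cc(O)c(OCC=C)c(C=O)c1O | intermediate
22 | (5S,8S,10S,9(11)E)-11-[4-(allyloxy)-3-formyl-2,5-bis(sulfooxy)phenyl]drim-9(11)-ene | C[C@H]1CC[C@H]2C(C)(C)CCC[C@]2(C)/C1=C/c1cc(OS(=O)(=O)O)c(OCC=C)c(C=O)c1OS(=O)(=O)O | intermediate
23 | (5S,8S,10S,9(11)E)-11-[3-formyl-4-hydroxy-2,5-bis(sulfooxy)phenyl]drim-9(11)-ene, CNP0309628.1 | C[C@H]1CC[C@H]2C(C)(C)CCC[C@]2(C)/C1=C/c1cc(OS(=O)(=O)O)c(O)c(C=O)c1OS(=O)(=O)O | target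

Total step count: 14. Longest linear sequence: 14 steps (from 1; the route is fully linear).

Steps most likely to fail

Step 7 (bears the label). The C4 cation may lose a proton, or the vinylsilane may be protodesilylated, before ring A closes. Bonding may also occur at C11 instead of C10, or the C9–C10 rotamer with the arm next to C8 may react. The fallback uses known reactions and closes ring A with palladium instead of the cation, so it answers only the first of these. It sets out from 11. Silver-catalysed iododesilylation of the alkyne (NIS, AgNO3 cat., acetone) would give the iodoalkyne F1, and diimide (2-nitrobenzenesulfonyl hydrazide, Et3N) would reduce it to the Z-vinyl iodide F2. SnCl4 at −78 °C would then close ring B alone, the C4 cation ending by loss of a methyl proton, to give the isopropenyl monocycle F3. A reductive Heck cyclisation (Pd(OAc)2, PPh3, HCO2Na, DMF, 80 °C), 6-exo onto the isopropenyl group with formate reduction of the neopentyl palladium species, would form C3–C4 with the gem-dimethyl carbon and come back to the route at 15.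

Step 11. Allyl alcohol may add to the formyl group or to C6′ of the quinone, or the vinyl quinone may tautomerise, faster than the exchange at C4′. The fallback avoids the allyl group and sets out from 19. Dithionite reduction would give the methoxy hydroquinone F4, and SO3·pyridine its bis(hydrogen sulfate) F5. The O4′ methyl group, activated by the ortho formyl group, would then be removed by sodium ethanethiolate in DMF (SN2 at the methyl carbon), coming back to the route at the target 23.

Step 13. Sulfation may stop at the 5′-monosulfate because the 2′-OH is flanked and hydrogen-bonded, and the hydroquinone may be reoxidised during the long reaction. The fallback goes through protected sulfate diesters and sets out from 21. 2,2,2-Trichloroethyl chlorosulfate with Et3N and DMAP in THF, a stronger sulfating electrophile, would give the bis(trichloroethyl sulfate) F6. Zinc with ammonium formate in methanol would remove both trichloroethyl groups by reductive fragmentation, coming back to the route at 22.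

Further compounds
F1 | step 7 | (5E,6S)-1-iodo-4,6,10-trimethyl-5-[(2,4,5-trimethoxyphenyl)methylidene]undec-9-en-1-yn-4-ol | C[C@H](/C(=C\c1cc(OC)c(OC)cc1OC)C(C)(O)CC#CI)CCC=C(C)C
F2 | step 7 | (1Z,5E,6S)-1-iodo-4,6,10-trimethyl-5-[(2,4,5-trimethoxyphenyl)methylidene]undeca-1,9-dien-4-ol | C[C@H](/C(=C\c1cc(OC)c(OC)cc1OC)C(C)(O)C/C=C\I)CCC=C(C)C
F3 | step 7 | ring-B monocycle carrying the C5 isopropenyl group, the C10 methyl and (Z)-3-iodoallyl groups and the (E)-arylmethylidene group, configuration as in 15 | C[C@H]1CC[C@@H](C(C)=C)[C@](C)(C/C=C\I)/C1=C/c1cc(OC)c(OC)cc1OC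
F4 | step 11 | (5S,8S,10S,9(11)E)-11-(3-formyl-2,5-dihydroxy-4-methoxyphenyl)drim-9(11)-ene | C[C@H]1CC[C@H]2C(C)(C)CCC[C@]2(C)/C1=C/c1cc(O)c(OC)c(C=O)c1O
F5 | step 11 | (5S,8S,10S,9(11)E)-11-[3-formyl-4-methoxy-2,5-bis(sulfooxy)phenyl]drim-9(11)-ene | C[C@H]1CC[C@H]2C(C)(C)CCC[C@]2(C)/C1=C/c1cc(OS(=O)(=O)O)c(OC)c(C=O)c1OS(=O)(=O)O
F6 | step 13 | bis(2,2,2-trichloroethyl sulfate) diester of 21 | C[C@H]1CC[C@H]2C(C)(C)CCC[C@]2(C)/C1=C/c1cc(OS(=O)(=O)OCC(Cl)(Cl)Cl)c(OCC=C)c(C=O)c1OS(=O)(=O)OCC(Cl)(Cl)Cl
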